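## Retrosynthetic overview

1. The C12–C13 bond is cut by a B-alkyl Suzuki–Miyaura coupling between the borane from a C9-vinyl decalin and (E)-3-iodobut-2-en-1-ol (from but-2-yn-1-ol).
2. The C8 carbinol comes from a C8 ketone by methylenation, epoxidation on the face anti to the C10 methyl, and hydride opening; the C8 oxygen is the dienol oxygen of the cycloaddition.
3. The strategy rests on the trans-decalin with quaternary C10: it is cut at C5–C10 and C8–C9, so rings A and B form together in one intramolecular Diels–Alder reaction. C10 and its methyl come from an (E)-3-methyl enoate (C9=C10), C5–C8 from a 1-silyloxy diene, and the equatorial C3 bromide next to the C4 gem-dimethyl group rides on the C1–C4 tether and selects the diene face.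
4. The triene is assembled from 2,2-dimethylpent-4-enal (C3–C6, C18, C19), methyl acetoacetate (C1, C9–C11), a methyl cuprate (C20) and crotonaldehyde (C7, C8).

Key step: step 9

Remarks:
- Bicyclic compounds carry labdane locants (decalin C1–C10, C11 on C9, C17 on C8, C20 = methyl on C10); "syn" and "anti" mean the same or the opposite face of the decalin as C20.
- The dienol is carried as its tert-butyldimethylsilyl ether. This raises the diene HOMO and lets O8 stay protected while the C11 ester is reduced.
- Assumption: (2R,5R)-2,5-diphenylpyrrolidine shields the enamine face as in the usual steric model and gives the (S)-bromide; if the sense proved opposite, the (2S,5S)-catalyst would be used.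

## Route

Step 1
Reactants: 1 2,2-dimethylpent-4-enal
Product: 3 3,3-dimethylhex-5-enal, via enol ether 2 (not isolated)
Conditions: Ph3P(CH2OMe)Cl, KOtBu, THF, 0 °C to rt; then 2 M HCl, THF, rt
Reagents that add atoms: (methoxymethyl)triphenylphosphonium chloride, COC[P+](c1ccccc1)(c1ccccc1)c1ccccc1.[Cl-]; water, O
Why: Wittig methoxymethylenation of the non-enolisable aldehyde and acid hydrolysis of the enol ether give the one-carbon homologue, the isolated terminal alkene being inert to both operations.

Step 2
Reactants: 3 3,3-dimethylhex-5-enal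
Product: 5 (2S)-2-bromo-3,3-dimethylhex-5-en-1-ol, via bromo aldehyde 4 (not isolated)
Conditions: (2R,5R)-2,5-diphenylpyrrolidine (20 mol %), PhCO2H (20 mol %), H2O, 4,4-dibromo-2,6-di-tert-butylcyclohexa-2,5-dien-1-one, CH2Cl2/pentane, −40 °C; then NaBH4, MeOH, −40 to 0 °C
Reagents that add atoms: 4,4-dibromo-2,6-di-tert-butylcyclohexa-2,5-dien-1-one, O=C1C(C(C)(C)C)=CC(Br)(Br)C=C1C(C)(C)C
Why: Enamine-catalysed α-bromination, in which one face of the (E)-enamine is blocked by a phenyl group of the C2-symmetric amine so that bromine is delivered to give the (S)-bromide (the future C3), and in situ NaBH4 reduction removes the epimerisable aldehyde before it can racemise.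

Step 3
Reactants: 5 (2S)-2-bromo-3,3-dimethylhex-5-en-1-ol
Product: 6 (2S)-2-bromo-3,3-dimethylhex-5-en-1-yl trifluoromethanesulfonate
Conditions: Tf2O, 2,6-lutidine, CH2Cl2, −78 °C; cold work-up, used at once
Reagents that add atoms: trifluoromethanesulfonic anhydride, O=S(=O)(OS(=O)(=O)C(F)(F)F)C(F)(F)F
Why: O-Sulfonylation of the primary alcohol at low temperature, the β-bromine slowing ionisation so that the triflate survives a short cold work-up.

Step 4
Reactants: 6 (2S)-2-bromo-3,3-dimethylhex-5-en-1-yl trifluoromethanesulfonate; 7 methyl acetoacetate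
Product: 8 methyl (6R)-6-bromo-7,7-dimethyl-3-oxodec-9-enoate
Conditions: 7, NaH, THF, 0 °C; n-BuLi, 0 °C; then 6, −78 to −20 °C; AcOH quench at −20 °C
Reagents that add atoms: none
Why: γ-Alkylation of the acetoacetate dianion by SN2 at the primary triflate, the neopentylic secondary C–Br being inert to displacement at this temperature so that the stereocentre is untouched (its descriptor changes to R only through the priority rules).

Step 5
Reactants: 8 methyl (6R)-6-bromo-7,7-dimethyl-3-oxodec-9-enoate
Product: 9 methyl (2Z,6R)-6-bromo-3-[(diethoxyphosphoryl)oxy]-7,7-dimethyldeca-2,9-dienoate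
Conditions: NaH, Et2O, 0 °C; ClP(O)(OEt)2, 0 °C
Reagents that add atoms: diethyl chlorophosphate, CCOP(=O)(Cl)OCC
Why: O-Phosphorylation of the chelated sodium enolate of the β-keto ester, whose U-shape fixes the (Z)-enol phosphate (phosphate cis to the ester).

Step 6
Reactants: 9 methyl (2Z,6R)-6-bromo-3-[(diethoxyphosphoryl)oxy]-7,7-dimethyldeca-2,9-dienoate
Product: 10 methyl (2E,6R)-6-bromo-3,7,7-trimethyldeca-2,9-dienoate
Conditions: Me2CuLi (from CuI and MeLi), Et2O, −78 to −45 °C
Reagents that add atoms: lithium dimethylcuprate, [Li+].C[Cu-]C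
Why: Addition–elimination of the cuprate on the β-phosphoryloxy enoate goes with retention, so the new methyl (C20) is cis to the ester and the (E)-enoate results, while the hindered secondary bromide does not couple at −45 °C.

Step 7
Reactants: 10 methyl (2E,6R)-6-bromo-3,7,7-trimethyldeca-2,9-dienoate; 11 crotonaldehyde
Product: 12 methyl (2E,6R,9E)-6-bromo-3,7,7-trimethyl-11-oxoundeca-2,9-dienoate
Conditions: second-generation Hoveyda–Grubbs catalyst RuCl2(H2IMes)(=CH-C6H4-2-OiPr) (5 mol %), 11 (5 equiv), CH2Cl2, 40 °C
Reagents that add atoms: none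
Why: Olefin cross-metathesis of the monosubstituted alkene with excess crotonaldehyde is E-selective, and the trisubstituted enoate does not engage the ruthenium carbene.

Step 8
Reactants: 12 methyl (2E,6R,9E)-6-bromo-3,7,7-trimethyl-11-oxoundeca-2,9-dienoate
Product: 13 methyl (2E,6R,8E,10E)-6-bromo-11-[(tert-butyldimethylsilyl)oxy]-3,7,7-trimethylundeca-2,8,10-trienoate
Conditions: TBSOTf, Et3N, Et2O, −78 to 0 °C
Reagents that add atoms: tert-butyldimethylsilyl trifluoromethanesulfonate, CC(C)(C)[Si](C)(C)OS(=O)(=O)C(F)(F)F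
Why: O-Silylation of the enal and γ-deprotonation at the CH2 next to the quaternary carbon give the 1-silyloxy diene, expected mainly as the (8E,10E)-isomer because the enal reacts through its s-trans form and the quaternary carbon takes the trans position on the new C8=C9 bond; any (10Z)-isomer is not expected to cyclise.

Step 9
Reactants: 13 methyl (2E,6R,8E,10E)-6-bromo-11-[(tert-butyldimethylsilyl)oxy]-3,7,7-trimethylundeca-2,8,10-trienoate
Product: 14 methyl (3R)-3-bromo-8-[(tert-butyldimethylsilyl)oxy]-4,4,10-trimethyl-trans-octal-6-ene-9-carboxylate (Br, O8 and CO2Me syn to C20, H5 anti)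
Conditions: PhMe (0.01 M), BHT, 2,6-di-tert-butyl-4-methylpyridine (0.2 equiv), sealed tube, 180 °C
Reagents that add atoms: none
Why: A thermal, concerted but asynchronous [4+2] cycloaddition of the type 1 intramolecular Diels–Alder class (a 2,8,10-undecatrienoate with a 1-oxygenated diene), in which the nucleophilic diene terminus C5 bonds to the enoate β-carbon C10 and C8 bonds to C9. Ring B (C5–C10) closes as the cyclohexene of the cycloaddition, and ring A (C1–C5, C10) closes through the same C5–C10 bond across the four-carbon tether, which folds as a chair. Suprafacial addition transfers the (E)-enoate geometry to C9/C10 (ester cis to the angular methyl) and the (E)-enol ether geometry to C8; the trans fusion at C5/C10 follows from the transition state with the ester endo and the tether anti, which also places O8 cis to the ester. The absolute sense comes from C3, whose bromine prefers the equatorial site of the chair tether, so that one diene face is selected. The step therefore needs endo over exo closure and this facial bias; the first rests on ester/diene secondary overlap and the second on the chair preference, while the C4 gem-dimethyl group (no [1,5]-hydrogen shift possible, Thorpe–Ingold folding) and the donor diene/acceptor enoate pairing supply the rate needed to build quaternary C10.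

Step 10
Reactants: 14 methyl (3R)-3-bromo-8-[(tert-butyldimethylsilyl)oxy]-4,4,10-trimethyl-trans-octal-6-ene-9-carboxylate
Product: 15 methyl (3R)-3-bromo-8-[(tert-butyldimethylsilyl)oxy]-4,4,10-trimethyl-trans-decalin-9-carboxylate
Conditions: TsNHNH2, NaOAc, DME/H2O, 85 °C
Reagents that add atoms: none
Why: Diimide reduction transfers two hydrogens concertedly to the only C=C bond (C6=C7) and touches neither the C–Br bond, the ester nor the silyl ether; no stereocentre is formed.

Step 11
Reactants: 15 methyl (3R)-3-bromo-8-[(tert-butyldimethylsilyl)oxy]-4,4,10-trimethyl-trans-decalin-9-carboxylate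
Product: 16 [(3R)-3-bromo-8-[(tert-butyldimethylsilyl)oxy]-4,4,10-trimethyl-trans-decalin-9-yl]methanol
Conditions: i-Bu2AlH, CH2Cl2, −78 to 0 °C; aqueous potassium sodium tartrate
Reagents that add atoms: none
Why: Aluminium hydride reduction of the methyl ester to the C11 alcohol, the silyl ether and the alkyl bromide being inert to i-Bu2AlH.

Step 12
Reactants: 16 [(3R)-3-bromo-8-[(tert-butyldimethylsilyl)oxy]-4,4,10-trimethyl-trans-decalin-9-yl]methanol
Product: 17 (3R)-3-bromo-8-[(tert-butyldimethylsilyl)oxy]-4,4,10-trimethyl-trans-decalin-9-carbaldehyde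
Conditions: Dess–Martin periodinane, pyridine, CH2Cl2, 0 °C to rt
Reagents that add atoms: none
Why: Dess–Martin oxidation under buffered, non-basic conditions gives the aldehyde without epimerising C9 or eliminating the β-silyloxy group.

Step 13
Reactants: 17 (3R)-3-bromo-8-[(tert-butyldimethylsilyl)oxy]-4,4,10-trimethyl-trans-decalin-9-carbaldehyde
Product: 18 tert-butyldimethylsilyl ether of (3R)-3-bromo-4,4,10-trimethyl-9-vinyl-trans-decalin-8-ol
Conditions: Ph3PCH3Br, KN(SiMe3)2, THF, 0 °C; then 17, −78 to 0 °C
Reagents that add atoms: methyltriphenylphosphonium bromide, C[P+](c1ccccc1)(c1ccccc1)c1ccccc1.[Br-]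
Why: Wittig methylenation, in which the small ylide adds to the hindered aldehyde faster than it deprotonates C9, a silyloxy group being a poor leaving group for β-elimination.

Step 14
Reactants: 18 tert-butyldimethylsilyl ether of (3R)-3-bromo-4,4,10-trimethyl-9-vinyl-trans-decalin-8-ol
Product: 19 (3R)-3-bromo-4,4,10-trimethyl-9-vinyl-trans-decalin-8-ol (OH syn to C20)
Conditions: Bu4NF, THF, rt to 45 °C
Reagents that add atoms: none
Why: Fluoride cleaves the Si–O bond, and the equatorial neopentylic bromide, which has no antiperiplanar hydrogen, resists both E2 and SN2.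

Step 15
Reactants: 19 (3R)-3-bromo-4,4,10-trimethyl-9-vinyl-trans-decalin-8-ol
Product: 20 (3R)-3-bromo-4,4,10-trimethyl-9-vinyl-trans-decalin-8-one
Conditions: Dess–Martin periodinane, pyridine, CH2Cl2, 0 °C
Reagents that add atoms: none
Why: Dess–Martin oxidation of the secondary alcohol, the pyridine buffer keeping the β,γ-unsaturated ketone out of conjugation and C9 (equatorial vinyl) unepimerised.

Step 16
Reactants: 20 (3R)-3-bromo-4,4,10-trimethyl-9-vinyl-trans-decalin-8-one
Product: 21 (3R)-3-bromo-4,4,10-trimethyl-8-methylidene-9-vinyl-trans-decalin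
Conditions: Zn, CH2Br2, TiCl4, THF/CH2Cl2, 0 °C to rt
Reagents that add atoms: dibromomethane, BrCBr
Why: Methylenation with the zinc/titanium gem-dimetallic carbenoid is non-basic and works on hindered, enolisable ketones, so C9 keeps its configuration and the vinyl group stays unconjugated.

Step 17
Reactants: 21 (3R)-3-bromo-4,4,10-trimethyl-8-methylidene-9-vinyl-trans-decalin
Product: 22 (3R)-3-bromo-8,17-epoxy-4,4,10-trimethyl-9-vinyl-trans-decalin (epoxide O anti to C20)
Conditions: mCPBA (1.05 equiv), NaHCO3, CH2Cl2, −20 to 0 °C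
Reagents that add atoms: 3-chloroperoxybenzoic acid, O=C(OO)c1cccc(Cl)c1
Why: Prilezhaev epoxidation, in which the 1,1-disubstituted exocyclic alkene is much more nucleophilic than the monosubstituted vinyl group and the peracid approaches C8 along the equatorial direction, anti to the axial C10 methyl, so that the oxygen ends anti to C20.

Step 18
Reactants: 22 (3R)-3-bromo-8,17-epoxy-4,4,10-trimethyl-9-vinyl-trans-decalin
Product: 23 (3R)-3-bromo-4,4,8,10-tetramethyl-9-vinyl-trans-decalin-8-ol (OH anti to C20, C17 syn)
Conditions: LiAlH4, Et2O, 0 °C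
Reagents that add atoms: none
Why: Hydride opens the spiro-epoxide by SN2 at the unhindered CH2 terminus, so the C8–O bond and its configuration are kept (equatorial OH, axial methyl), and the neopentylic equatorial bromide is not displaced at 0 °C.

Step 19
Reactants: 24 but-2-yn-1-ol
Product: 27 (E)-3-iodobut-2-en-1-ol, via aluminium alkoxide 25 (not isolated), via alkenylzirconocene 26 (not isolated)
Conditions: i-Bu2AlH (1 equiv), THF, 0 °C; Cp2ZrCl2 and i-Bu2AlH (gives Cp2Zr(H)Cl), THF, 0 °C to rt; then I2, −78 to 0 °C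
Reagents that add atoms: iodine, II
Why: Hydrozirconation is a syn addition which, with the alcohol masked as its bulky aluminium alkoxide, places zirconium on the methyl-bearing carbon, and iodinolysis with retention gives the (E)-iodide (methyl cis to CH2OH).

Step 20
Reactants: 23 (3R)-3-bromo-4,4,8,10-tetramethyl-9-vinyl-trans-decalin-8-ol; 27 (E)-3-iodobut-2-en-1-ol
Product: 29 (2E)-5-[(1S,2S,4aS,6R,8aR)-6-bromo-2-hydroxy-2,5,5,8a-tetramethyldecahydronaphthalen-1-yl]-3-methylpent-2-en-1-ol, via alkylborane 28 (not isolated)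
Conditions: 9-BBN-H (2.5 equiv), THF, rt to 50 °C; then 27, Pd(dppf)Cl2 (5 mol %), AsPh3, Cs2CO3, DMF/H2O, rt
Reagents that add atoms: none
Why: Anti-Markovnikov hydroboration of the vinyl group and B-alkyl Suzuki–Miyaura coupling, in which zerovalent palladium inserts into the alkenyl C–I bond and not into the unactivated C–Br bond and the alkene geometry is retained, give the (13E)-allylic alcohol directly.

## Compound list

1 | 2,2-dimethylpent-4-enal | C=CCC(C)(C)C=O | starting material
2 | 1-methoxy-3,3-dimethylhexa-1,5-diene (E/Z mixture) | C=CCC(C)(C)C=COC | intermediate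
3 | 3,3-dimethylhex-5-enal | C=CCC(C)(C)CC=O | intermediate
4 | (2S)-2-bromo-3,3-dimethylhex-5-enal | C=CCC(C)(C)[C@H](Br)C=O | intermediate
5 | (2S)-2-bromo-3,3-dimethylhex-5-en-1-ol | C=CCC(C)(C)[C@H](Br)CO | intermediate
6 | (2S)-2-bromo-3,3-dimethylhex-5-en-1-yl trifluoromethanesulfonate | C=CCC(C)(C)[C@H](Br)COS(=O)(=O)C(F)(F)F | intermediate
7 | methyl acetoacetate | COC(=O)CC(C)=O | starting material
8 | methyl (6R)-6-bromo-7,7-dimethyl-3-oxodec-9-enoate | C=CCC(C)(C)[C@H](Br)CCC(=O)CC(=O)OC | intermediate
9 | methyl (2Z,6R)-6-bromo-3-[(diethoxyphosphoryl)oxy]-7,7-dimethyldeca-2,9-dienoate | C=CCC(C)(C)[C@H](Br)CC/C(OP(=O)(OCC)OCC)=C/C(=O)OC | intermediate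
10 | methyl (2E,6R)-6-bromo-3,7,7-trimethyldeca-2,9-dienoate | C=CCC(C)(C)[C@H](Br)CC/C(C)=C/C(=O)OC | intermediate
11 | crotonaldehyde, (E)-but-2-enal | C/C=C/C=O | starting material
12 | methyl (2E,6R,9E)-6-bromo-3,7,7-trimethyl-11-oxoundeca-2,9-dienoate | O=C/C=C/CC(C)(C)[C@H](Br)CC/C(C)=C/C(=O)OC | intermediate
13 | methyl (2E,6R,8E,10E)-6-bromo-11-[(tert-butyldimethylsilyl)oxy]-3,7,7-trimethylundeca-2,8,10-trienoate | CC(C)(C)[Si](C)(C)O/C=C/C=C/C(C)(C)[C@H](Br)CC/C(C)=C/C(=O)OC | intermediate
14 | Diels–Alder adduct: C9 methyl ester, C8 OTBS, C6=C7, C3 Br (3R) on the trans-fused bicycle; Br, O8 and CO2Me syn to C20, H5 anti | COC(=O)[C@H]1[C@]2(C)CC[C@@H](Br)C(C)(C)[C@H]2C=C[C@H]1O[Si](C)(C)C(C)(C)C | intermediate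
15 | saturated ester (14 with C6–C7 single bond) | COC(=O)[C@H]1[C@]2(C)CC[C@@H](Br)C(C)(C)[C@H]2CC[C@H]1O[Si](C)(C)C(C)(C)C | intermediate
16 | C11 primary alcohol, C8 OTBS | OC[C@H]1[C@]2(C)CC[C@@H](Br)C(C)(C)[C@H]2CC[C@H]1O[Si](C)(C)C(C)(C)C | intermediate
17 | C11 aldehyde, C8 OTBS | O=C[C@H]1[C@]2(C)CC[C@@H](Br)C(C)(C)[C@H]2CC[C@H]1O[Si](C)(C)C(C)(C)C | intermediate
18 | C9 vinyl, C8 OTBS | C=C[C@H]1[C@]2(C)CC[C@@H](Br)C(C)(C)[C@H]2CC[C@H]1O[Si](C)(C)C(C)(C)C | intermediate
19 | C9 vinyl, C8 secondary alcohol (OH syn to C20) | C=C[C@H]1[C@]2(C)CC[C@@H](Br)C(C)(C)[C@H]2CC[C@H]1O | intermediate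
20 | C9 vinyl, C8 ketone | C=C[C@H]1[C@]2(C)CC[C@@H](Br)C(C)(C)[C@H]2CCC1=O | intermediate
21 | C9 vinyl, C8(17) exocyclic methylene | C=C[C@H]1[C@]2(C)CC[C@@H](Br)C(C)(C)[C@H]2CCC1=C | intermediate
22 | C9 vinyl, 8,17-epoxide (O anti to C20) | C=C[C@H]1[C@]2(C)CC[C@@H](Br)C(C)(C)[C@H]2CC[C@]1(C3)O3 | intermediate
23 | C9 vinyl, C8 tertiary alcohol (OH anti to C20, C17 syn) | C=C[C@H]1[C@]2(C)CC[C@@H](Br)C(C)(C)[C@H]2CC[C@]1(C)O | intermediate
24 | but-2-yn-1-ol | CC#CCO | starting material
25 | diisobutylaluminium but-2-yn-1-olate | CC#CCO[Al](CC(C)C)CC(C)C | intermediate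
26 | (E)-alkenylzirconocene chloride of 25 (Zr on C3, trans to CH2O) | C/C(=C\CO[Al](CC(C)C)CC(C)C)[Zr+2]Cl.c1cc[cH-]c1.c1cc[cH-]c1 | intermediate
27 | (E)-3-iodobut-2-en-1-ol | C/C(I)=C\CO | intermediate
28 | B-alkyl-9-borabicyclo[3.3.1]nonane from 23 (boron on C12) | C1CCC2CCCC1B2CC[C@H]1[C@]2(C)CC[C@@H](Br)C(C)(C)[C@H]2CC[C@]1(C)O | intermediate
29 | (2E)-5-[(1S,2S,4aS,6R,8aR)-6-bromo-2-hydroxy-2,5,5,8a-tetramethyldecahydronaphthalen-1-yl]-3-methylpent-2-en-1-ol | C/C(=C\CO)CC[C@H]1[C@]2(C)CC[C@@H](Br)C(C)(C)[C@H]2CC[C@]1(C)O | target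

## Step count and risks

Total steps: 20. Longest linear sequence: 19 (steps 1–18 and 20); step 19 is a one-step side branch.

**Step 9 (cycloaddition).** The ring closure may be too slow at a temperature that the bromide and the silyl dienol ether tolerate, because a β,β-disubstituted enoate is a weak dienophile. Exo (cis-fused) closure, or addition to the other diene face (bromine axial on the tether), may also compete, since the equatorial preference of bromine beside a gem-dimethyl group is small. The facial isomers are diastereomers and separable, so the optical purity of the target is not at stake, only material. Fallback (a lower-LUMO dienophile), setting out from 13: i-Bu2AlH at −78 °C reduces only the enoate to (2E,6R,8E,10E)-6-bromo-11-[(tert-butyldimethylsilyl)oxy]-3,7,7-trimethylundeca-2,8,10-trien-1-ol F1, and MnO2 gives the corresponding trienal F2. Its thermal intramolecular Diels–Alder reaction (toluene, 110–140 °C, aldehyde endo) should give the C6=C7 unsaturated aldehyde adduct F3. Diimide from dipotassium azodicarboxylate and AcOH (no sulfonyl hydrazide, which would condense with the aldehyde) then saturates C6=C7, and the route is rejoined at 17.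

**Step 4 (dianion alkylation).** E2 loss of triflic acid, or attack of the strongly basic dianion on bromine with loss of triflate (reductive elimination to an alkene), may outrun SN2 at the β-branched CH2OTf carbon, and the product enolate may close onto the C–Br carbon if the mixture warms. Fallback (a soft, weakly basic nucleophile and a later two-carbon homologation), setting out from 6: di-tert-butyl malonate and NaH (THF, 0 °C to rt) should give di-tert-butyl 2-[(2R)-2-bromo-3,3-dimethylhex-5-en-1-yl]propanedioate F4. CF3CO2H followed by heating in toluene (ester cleavage and decarboxylation) gives (4R)-4-bromo-5,5-dimethyloct-7-enoic acid F5. Carbonyldiimidazole converts it into the acyl imidazolide F6, which with Mg(O2CCH2CO2Me)2 undergoes C-acylation and decarboxylation to return to the route at 8.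

**Step 2 (α-bromination).** Enamine formation at an aldehyde flanked by a quaternary carbon may be slow, and the α-bromo aldehyde may racemise through enamine or enol before it is reduced, eroding the enantiomeric purity on which every later stereocentre depends. Fallback (auxiliary control with separable diastereomers), setting out from 3: Pinnick oxidation (NaClO2, NaH2PO4, 2-methylbut-2-ene) gives 3,3-dimethylhex-5-enoic acid F7. Pivaloyl chloride/Et3N and lithiated (4S)-4-benzyl-1,3-oxazolidin-2-one give (4S)-4-benzyl-3-(3,3-dimethylhex-5-enoyl)-1,3-oxazolidin-2-one F8. Its dibutylboron enolate (Bu2BOTf, i-Pr2NEt) is brominated by N-bromosuccinimide on the face remote from the benzyl group to give (4S)-4-benzyl-3-[(2S)-2-bromo-3,3-dimethylhex-5-enoyl]-1,3-oxazolidin-2-one F9, which is purified as a single diastereomer. LiBH4 removes the auxiliary reductively, and the route is rejoined at 5.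

## Further compounds

F1 | step 9 | (2E,6R,8E,10E)-6-bromo-11-[(tert-butyldimethylsilyl)oxy]-3,7,7-trimethylundeca-2,8,10-trien-1-ol | CC(C)(C)[Si](C)(C)O/C=C/C=C/C(C)(C)[C@H](Br)CC/C(C)=C/CO
F2 | step 9 | (2E,6R,8E,10E)-6-bromo-11-[(tert-butyldimethylsilyl)oxy]-3,7,7-trimethylundeca-2,8,10-trienal | CC(C)(C)[Si](C)(C)O/C=C/C=C/C(C)(C)[C@H](Br)CC/C(C)=C/C=O
F3 | step 9 | aldehyde adduct: C9 CHO, C8 OTBS, C6=C7, C3 Br on the trans-fused bicycle (Br, O8 and CHO syn to C20) | O=C[C@H]1[C@]2(C)CC[C@@H](Br)C(C)(C)[C@H]2C=C[C@H]1O[Si](C)(C)C(C)(C)C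
F4 | step 4 | di-tert-butyl 2-[(2R)-2-bromo-3,3-dimethylhex-5-en-1-yl]propanedioate | C=CCC(C)(C)[C@H](Br)CC(C(=O)OC(C)(C)C)C(=O)OC(C)(C)C
F5 | step 4 | (4R)-4-bromo-5,5-dimethyloct-7-enoic acid | C=CCC(C)(C)[C@H](Br)CCC(=O)O
F6 | step 4 | (4R)-4-bromo-1-(imidazol-1-yl)-5,5-dimethyloct-7-en-1-one | C=CCC(C)(C)[C@H](Br)CCC(=O)n1ccnc1
F7 | step 2 | 3,3-dimethylhex-5-enoic acid | C=CCC(C)(C)CC(=O)O
F8 | step 2 | (4S)-4-benzyl-3-(3,3-dimethylhex-5-enoyl)-1,3-oxazolidin-2-one | C=CCC(C)(C)CC(=O)N1[C@@H](Cc2ccccc2)COC1=O
F9 | step 2 | (4S)-4-benzyl-3-[(2S)-2-bromo-3,3-dimethylhex-5-enoyl]-1,3-oxazolidin-2-one | C=CCC(C)(C)[C@H](Br)C(=O)N1[C@@H](Cc2ccccc2)COC1=O
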